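Assumption: methyl 3-oxooctadecanoate 1 is taken as a catalogue β-keto ester, and the route starts from it.

## The problem

Target 11 is (R)-5,8-dihydroxy-2-pentadecylchroman-4-one. Ring A, a benzene ring (C4a, C5, C6, C7, C8, C8a), is fused to ring B, a dihydropyranone (O1, C2, C3, C4, C4a, C8a), and C2 carries the C15 chain and the only stereocenter. Ring A bears four substituents in a row (C5–OH, the C4 ketone on C4a, O1 on C8a, C8–OH). No simple arene has this 2,3,6-trioxygenated aryl ketone pattern, and a route that builds it must still tell the C8a oxygen from the C5 oxygen, both ortho to the acyl group. C2 stands alone, so nothing in the molecule can relay its configuration and it must come from a catalyst or reagent. The C2–O1 bond is β to the C4 ketone, so enolisation at C3 by base or Lewis acid can expel the C8a phenoxide and reclose ring B as the racemate. Ring A is a hydroquinone, sensitive to air under base, and the usual end-game of cleaving two aryl methyl ethers with a boron halide is the treatment the C2–O1 bond tolerates least. The feature that offers a way out is the para relation of C5–OH and C8–OH across ring A: in the quinone form of ring A, C8a is the β-carbon of both the C5 carbonyl and the C4 ketone. O1 can therefore be bonded to C8a, a plain C–H position of a 2-acylhydroquinone, by conjugate addition of the C2 hydroxyl, and ring A returns at the oxidation level of the target with the stereocenter untouched.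

## Retrosynthesis

**O1–C8a (11 ⇒ 10 ⇒ 9 ⇒ 8).** The aryl ether bond O1–C8a is cut, with a change of oxidation level: 11 is the reduced form of ring-closed quinone 10, which arises from acylquinone 9 and thus from hydroquinone 8. The neighbouring cuts of ring B are O1–C2 and C2–chain. Both need a ring A that already carries three oxygens, and both make or endanger the stereogenic C2–O1 bond under equilibrating or basic conditions. The chosen cut leaves that bond alone and removes one oxygen from the arene. Precursor 8 is a monocyclic 2,5-dihydroxyphenyl ketone with an open chain, a 1,2,4-trisubstituted benzene in place of a 1,2,3,4-tetrasubstituted one. The forward reaction must oxidise 8 to 9 without touching the secondary alcohol and let that alcohol add to the quinone carbon that becomes C8a faster than the β-hydroxy ketone loses water. Over-oxidation of the product to 10 is accepted and undone by reduction.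

**O–benzyl (8 ⇒ 7).** The two phenolic O–H bonds of 8 are traced back to benzyl ethers in 7. Benzyl is preferred to methyl because it is removed by neutral hydrogenolysis, and it is removed before ring B exists, so no deprotection is ever run on the chromanone. The forward step must cleave two aryl benzyl ethers without reducing the aryl ketone.

**Aryl–carbonyl bond (7 ⇒ 6 + 3).** The bond between the ring and the ketone carbon (the future C4a–C4) is cut, giving aryllithium 6 and Weinreb amide 3. The neighbouring cut, between the α- and β-carbons of the ketone, would be an acetate-type aldol addition of a methyl aryl ketone to an unbranched aldehyde, a reaction class in which enantiocontrol is only moderate. The chosen cut places the stereocenter in a C18 acid derivative, where it sits next to an ester and can be set by ketone hydrogenation. The forward reaction must stop at the ketone and tolerate the free hydroxyl of 3.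

**Amide and carbinol (3 ⇒ 2 ⇒ 1).** The amide C–N bond of 3 goes back to the methyl ester 2, and the carbinol C–H bond of 2 to the prochiral ketone of 1. This is the only stereocenter-forming step. It is placed first, on the cheapest material, and the configuration is never part of a later bond-forming event.

**Aryl metal (6 ⇒ 5 ⇒ 4).** The C–Li bond of 6 comes from the C–Br bond of 5, and the benzyl ethers of 5 from bromohydroquinone 4. Compound 4 already has the para-dioxygen pattern, and its bromine fixes where the acyl group enters.

## Roads not taken

**Alternative 1:** The cut most chemists would draw first is the bond from C2 to the chain. Copper-catalysed asymmetric conjugate addition of pentadecylmagnesium bromide A3 to 5,8-dimethoxychromone A2 would give (R)-5,8-dimethoxy-2-pentadecylchroman-4-one A4, followed by cleavage of both methyl ethers. A2 would come from 1-(2-hydroxy-3,6-dimethoxyphenyl)ethan-1-one A1 by one-carbon homologation and cyclisation.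
- A1 is exactly the 2,3,6-trioxygenated aryl ketone that no simple building block offers.
- The acceptor is deactivated: the C5 methoxy group donates into the C4 carbonyl and O1 into C2.
- The magnesium enolate of A4 can expel the C8a phenoxide and lose configuration.
- The end-game is a double aryl methyl ether cleavage by a boron trihalide on a molecule whose C2–O1 bond is labile to Lewis acid.
- The chosen plan never forms an enolate of the closed ring under basic conditions and ends with a reduction in water.

**Alternative 2:** Cut O1–C2. The forward key step is an enantioselective intramolecular oxa-Michael addition of the phenol of (E)-1-(2-hydroxy-3,6-dimethoxyphenyl)octadec-2-en-1-one A6 under a chiral bifunctional amine catalyst, giving A4. A6 would come from A1 and hexadecanal A5.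
- The addition is reversible and, for a β-alkyl enone without a second activating group, an uncatalysed closure and the equilibrium itself erode enantiopurity.
- The condensation of an enolisable long-chain aldehyde with the ketone is unclean.
- A1 and the demethylation are still needed.
- The chosen plan forms the other bond of O1, so the stereogenic C–O bond comes from a ketone hydrogenation and is never subject to an equilibrium.

**Alternative 3:** Cut C4–C4a. The forward key step is an intramolecular Friedel–Crafts acylation of (R)-3-(2,5-dimethoxyphenoxy)octadecanoic acid A7 in strong acid, giving A4.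
- A7 needs an aryl ether at a secondary carbon β to a carboxyl group, made by displacement with inversion, where elimination to the enoate is the expected competitor.
- The acid of the ring closure can expel the phenol from A7 by the same β-elimination.
- The acylation must occur at the hindered position between two oxygen-bearing carbons.
- The product is again A4 with its demethylation, and the sequence is longer than the chosen one.

Key step: step 6

## Route

Step 1
Reactants: 1 methyl 3-oxooctadecanoate
Product: 2 methyl (R)-3-hydroxyoctadecanoate
Conditions: H2 (10 bar), RuCl2[(R)-BINAP] (0.5 mol %), MeOH, 50 °C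
Reagents that add atoms: none
Why: Noyori asymmetric hydrogenation of a β-keto ester: the ester carbonyl chelates ruthenium and the (R)-BINAP ligand directs hydride to one face of the ketone, as for other 3-oxoalkanoates, which sets the only stereocenter of the route (the future C2) as R.

Step 2
Reactants: 2 methyl (R)-3-hydroxyoctadecanoate
Product: 3 (R)-3-hydroxy-N-methoxy-N-methyloctadecanamide
Conditions: MeNH(OMe)·HCl (1.6 equiv), iPrMgCl (4.3 equiv), THF, −20 to 0 °C; aq NH4Cl
Reagents that add atoms: N,O-dimethylhydroxylamine hydrochloride, CNOC.Cl
Why: Weinreb amide formation by aminolysis of the ester with the chloromagnesium amide of N,O-dimethylhydroxylamine; the free hydroxyl is only converted into its magnesium alkoxide and the stereocenter is not involved.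

Step 3
Reactants: 4 2-bromobenzene-1,4-diol (bromohydroquinone)
Product: 5 2-bromo-1,4-bis(benzyloxy)benzene
Conditions: BnBr (2.2 equiv), K2CO3 (2.5 equiv), DMF, 60 °C, N2
Reagents that add atoms: benzyl bromide, BrCc1ccccc1
Why: Williamson ether synthesis on both phenols; benzyl is chosen because it survives aryllithium chemistry and is later removed by neutral hydrogenolysis.

Step 4
Reactants: 5 2-bromo-1,4-bis(benzyloxy)benzene; 3 (R)-3-hydroxy-N-methoxy-N-methyloctadecanamide
Product: 7 (R)-1-[2,5-bis(benzyloxy)phenyl]-3-hydroxyoctadecan-1-one, via aryllithium 6 (not isolated)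
Conditions: 5 (2.4 equiv), n-BuLi (2.4 equiv), THF, −78 °C; then 3 (1 equiv), −78 °C; aq NH4Cl at −78 °C
Reagents that add atoms: none
Why: Bromine–lithium exchange gives 6; its first equivalent deprotonates the hydroxyl of 3 and the second adds to the amide, whose chelated tetrahedral intermediate holds until the quench and prevents over-addition (Weinreb ketone synthesis). The β-hydroxy ketone is set free only on the mildly acidic quench, so retro-aldol cleavage and dehydration have no opportunity.

Step 5
Reactants: 7 (R)-1-[2,5-bis(benzyloxy)phenyl]-3-hydroxyoctadecan-1-one
Product: 8 (R)-1-(2,5-dihydroxyphenyl)-3-hydroxyoctadecan-1-one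
Conditions: H2 (1 atm), Pd/C (10 %), EtOAc, rt, stopped after two equivalents of H2
Reagents that add atoms: none
Why: Hydrogenolysis of two aryl benzyl ethers under neutral conditions; the aryl ketone, hydrogen-bonded to the ortho phenol as it is freed, and the non-benzylic secondary alcohol should remain.

Step 6
Reactants: 8 (R)-1-(2,5-dihydroxyphenyl)-3-hydroxyoctadecan-1-one
Product: 11 (R)-5,8-dihydroxy-2-pentadecylchroman-4-one, via acylquinone 9 (not isolated), via ring-closed quinone 10 (not isolated)
Conditions: divided cell, reticulated vitreous carbon anode, Pt cathode, LiClO4 (0.1 M), 2,6-lutidine (4.5 equiv, anolyte), MeCN/(CF3)2CHOH 9:1, constant current to 4.2 F/mol, rt, N2; then Na2S2O4, H2O/EtOAc, rt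
Reagents that add atoms: none
Why: Proposed new method: anodic two-electron, two-proton oxidation of hydroquinone 8 gives acylquinone 9, in which the ring carbon that becomes C8a is the β-carbon of both the adjacent ring carbonyl and the side-chain ketone, so the tethered secondary hydroxyl adds there and enolisation restores the aromatic ring as 11. The closest known reaction types are the anodic oxidation of hydroquinones and catechols in the presence of nucleophiles, which runs through the same oxidation, Michael addition, oxidation sequence, and the addition of heteroatom nucleophiles next to the acyl group of 2-acyl-1,4-benzoquinones; what is new is the intramolecular use of an unactivated secondary alcohol to close a chromanone. Ring B closes in the 6-endo-trig mode, the counterpart of the chalcone-to-flavanone closure with donor and acceptor exchanged. No stereocenter is formed: the C2–O1 bond is neither made nor broken, so the configuration from step 1 is carried through. Regioselectivity comes from the substrate, since the attacked carbon is the only doubly activated position and the only one the tether can reach in a six-membered transition state; chemoselectivity rests on the low oxidation potential of the hydroquinone, far below that of the alcohol, the lutidine or the solvent. Because 11 carries one more oxygen donor than 8 it should be oxidised more easily, so the electrolysis is taken to four faradays per mole to collect the material as quinone 10, and the dithionite work-up returns 11. The non-nucleophilic, hydrogen-bond-donating medium activates the quinone and keeps water and strong base away from 9 and 10, which should suppress dehydration of the β-hydroxy ketone and opening of ring B by β-elimination.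

## Compound list

1 | methyl 3-oxooctadecanoate | CCCCCCCCCCCCCCCC(=O)CC(=O)OC | starting material
2 | methyl (R)-3-hydroxyoctadecanoate | CCCCCCCCCCCCCCC[C@@H](O)CC(=O)OC | intermediate
3 | (R)-3-hydroxy-N-methoxy-N-methyloctadecanamide | CCCCCCCCCCCCCCC[C@@H](O)CC(=O)N(C)OC | intermediate
4 | 2-bromobenzene-1,4-diol (bromohydroquinone) | Oc1ccc(O)c(Br)c1 | starting material
5 | 2-bromo-1,4-bis(benzyloxy)benzene | Brc1cc(OCc2ccccc2)ccc1OCc1ccccc1 | intermediate
6 | [2,5-bis(benzyloxy)phenyl]lithium | [Li]c1cc(OCc2ccccc2)ccc1OCc1ccccc1 | intermediate
7 | (R)-1-[2,5-bis(benzyloxy)phenyl]-3-hydroxyoctadecan-1-one | CCCCCCCCCCCCCCC[C@@H](O)CC(=O)c1cc(OCc2ccccc2)ccc1OCc1ccccc1 | intermediate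
8 | (R)-1-(2,5-dihydroxyphenyl)-3-hydroxyoctadecan-1-one | CCCCCCCCCCCCCCC[C@@H](O)CC(=O)c1cc(O)ccc1O | intermediate
9 | 2-[(R)-3-hydroxyoctadecanoyl]cyclohexa-2,5-diene-1,4-dione | CCCCCCCCCCCCCCC[C@@H](O)CC(=O)C1=CC(=O)C=CC1=O | intermediate
10 | (R)-2-pentadecyl-2,3-dihydro-4H-chromene-4,5,8-trione | CCCCCCCCCCCCCCC[C@@H]1CC(=O)C2=C(O1)C(=O)C=CC2=O | intermediate
11 | (R)-5,8-dihydroxy-2-pentadecylchroman-4-one | CCCCCCCCCCCCCCC[C@@H]1CC(=O)c2c(O)ccc(O)c2O1 | target

## Step count and risks

Total steps: 6. Longest linear sequence: 5 (steps 1, 2, 4, 5, 6).

**Step 6 (key step, proposed new method).**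
- Most likely failure: loss of water from the β-hydroxy ketone at the stage of acylquinone 9, whose α-hydrogens are acidified by the quinone-bound carbonyl, or self-condensation of 9 before ring B closes.
- Second concern: erosion of configuration by reversible opening of ring B in quinone 10, where the oxygen on C8a is a vinylogous carboxylate leaving group.
- Fallback (known chemistry; ring B is closed at O1–C2 with inversion): it sets out from 1. Hydrogenation as in step 1 but with RuCl2[(S)-BINAP] should give methyl (S)-3-hydroxyoctadecanoate F1, which is converted as in step 2 into (S)-3-hydroxy-N-methoxy-N-methyloctadecanamide F2. 2,5-Dimethoxyphenol F3 is converted with MOMCl and iPr2NEt into 1,4-dimethoxy-2-(methoxymethoxy)benzene F4. F4 is lithiated with n-BuLi (THF, 0 °C) at the position flanked by two oxygen groups and added to F2 as in step 4, giving (S)-1-[3,6-dimethoxy-2-(methoxymethoxy)phenyl]-3-hydroxyoctadecan-1-one F5. HCl in MeOH removes the acetal to give (S)-3-hydroxy-1-(2-hydroxy-3,6-dimethoxyphenyl)octadecan-1-one F6. Mitsunobu cyclisation (PPh3, DIAD, THF) then closes O1–C2 with inversion to (R)-5,8-dimethoxy-2-pentadecylchroman-4-one F7. Oxidative demethylation with (NH4)2Ce(NO3)6 in MeCN/H2O at 0 °C leads to quinone 10, where the fallback rejoins the route; Na2S2O4 as in step 6 then gives 11.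

**Step 4.**
- Most likely failure: the aryllithium acts as a base on the amide (deprotonation at the α-carbon or at the N-methoxy group with loss of formaldehyde) instead of adding, or the lithium alkoxide of 3 aggregates and reacts incompletely at −78 °C. Warming is limited because 6 can transfer its charge to the benzylic position of the neighbouring ether.
- Fallback (carbon–carbon bond formed at the aldehyde level, then oxidation): it sets out from 2. TBSCl and imidazole give methyl (R)-3-[(tert-butyldimethylsilyl)oxy]octadecanoate F8, and DIBAL-H (CH2Cl2, −78 °C) gives (R)-3-[(tert-butyldimethylsilyl)oxy]octadecanal F9. One equivalent of aryllithium 6, made from 5 as in step 4, adds to F9 to give (3R)-1-[2,5-bis(benzyloxy)phenyl]-3-[(tert-butyldimethylsilyl)oxy]octadecan-1-ol F10 as both C1 epimers. MnO2 (CH2Cl2) oxidises both to (R)-1-[2,5-bis(benzyloxy)phenyl]-3-[(tert-butyldimethylsilyl)oxy]octadecan-1-one F11. HF·pyridine in THF removes the silyl group and returns to the route at 7.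

**Step 5.**
- Most likely failure: over-reduction of the aryl ketone once the benzyl groups are gone, or air oxidation of hydroquinone 8 during isolation.
- Fallback (oxidative unmasking that bypasses 8): it sets out from 3. 2-Bromo-1,4-dimethoxybenzene F12 is lithiated with n-BuLi (THF, −78 °C) and added to 3 as in step 4 to give (R)-1-(2,5-dimethoxyphenyl)-3-hydroxyoctadecan-1-one F13. Oxidative demethylation with (NH4)2Ce(NO3)6 in MeCN/H2O at 0 °C leads directly to acylquinone 9, where the fallback re-enters step 6: ring closure and further oxidation to 10 in the same flask, then Na2S2O4 to 11.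

## Further compounds

F1 | step 6 | methyl (S)-3-hydroxyoctadecanoate | CCCCCCCCCCCCCCC[C@H](O)CC(=O)OC
F2 | step 6 | (S)-3-hydroxy-N-methoxy-N-methyloctadecanamide | CCCCCCCCCCCCCCC[C@H](O)CC(=O)N(C)OC
F3 | step 6 | 2,5-dimethoxyphenol | COc1ccc(OC)c(O)c1
F4 | step 6 | 1,4-dimethoxy-2-(methoxymethoxy)benzene | COCOc1cc(OC)ccc1OC
F5 | step 6 | (S)-1-[3,6-dimethoxy-2-(methoxymethoxy)phenyl]-3-hydroxyoctadecan-1-one | CCCCCCCCCCCCCCC[C@H](O)CC(=O)c1c(OC)ccc(OC)c1OCOC
F6 | step 6 | (S)-3-hydroxy-1-(2-hydroxy-3,6-dimethoxyphenyl)octadecan-1-one | CCCCCCCCCCCCCCC[C@H](O)CC(=O)c1c(OC)ccc(OC)c1O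
F7 | step 6 | (R)-5,8-dimethoxy-2-pentadecylchroman-4-one | CCCCCCCCCCCCCCC[C@@H]1CC(=O)c2c(OC)ccc(OC)c2O1
F8 | step 4 | methyl (R)-3-[(tert-butyldimethylsilyl)oxy]octadecanoate | CCCCCCCCCCCCCCC[C@@H](O[Si](C)(C)C(C)(C)C)CC(=O)OC
F9 | step 4 | (R)-3-[(tert-butyldimethylsilyl)oxy]octadecanal | CCCCCCCCCCCCCCC[C@@H](O[Si](C)(C)C(C)(C)C)CC=O
F10 | step 4 | (3R)-1-[2,5-bis(benzyloxy)phenyl]-3-[(tert-butyldimethylsilyl)oxy]octadecan-1-ol (both C1 epimers) | CCCCCCCCCCCCCCC[C@@H](O[Si](C)(C)C(C)(C)C)CC(O)c1cc(OCc2ccccc2)ccc1OCc1ccccc1
F11 | step 4 | (R)-1-[2,5-bis(benzyloxy)phenyl]-3-[(tert-butyldimethylsilyl)oxy]octadecan-1-one | CCCCCCCCCCCCCCC[C@@H](O[Si](C)(C)C(C)(C)C)CC(=O)c1cc(OCc2ccccc2)ccc1OCc1ccccc1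
F12 | step 5 | 2-bromo-1,4-dimethoxybenzene | COc1ccc(OC)c(Br)c1
F13 | step 5 | (R)-1-(2,5-dimethoxyphenyl)-3-hydroxyoctadecan-1-one | CCCCCCCCCCCCCCC[C@@H](O)CC(=O)c1cc(OC)ccc1OC
A1 | alternative 1 | 1-(2-hydroxy-3,6-dimethoxyphenyl)ethan-1-one | CC(=O)c1c(O)c(OC)ccc1OC
A2 | alternative 1 | 5,8-dimethoxy-4H-chromen-4-one | COc1ccc(OC)c2c1occc2=O
A3 | alternative 1 | pentadecylmagnesium bromide | CCCCCCCCCCCCCCC[Mg]Br
A4 | alternative 1 | (R)-5,8-dimethoxy-2-pentadecylchroman-4-one | CCCCCCCCCCCCCCC[C@@H]1CC(=O)c2c(OC)ccc(OC)c2O1
A5 | alternative 2 | hexadecanal | CCCCCCCCCCCCCCCC=O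
A6 | alternative 2 | (E)-1-(2-hydroxy-3,6-dimethoxyphenyl)octadec-2-en-1-one | CCCCCCCCCCCCCCC/C=C/C(=O)c1c(O)c(OC)ccc1OC
A7 | alternative 3 | (R)-3-(2,5-dimethoxyphenoxy)octadecanoic acid | CCCCCCCCCCCCCCC[C@@H](Oc1cc(OC)ccc1OC)CC(=O)O
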